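**Assumption:** Kanzonol L has no stereocentres and no stereogenic double bonds (it is achiral), so "single enantiomer" is taken to mean the single constitutional isomer drawn; no stereocontrol is needed.

## Retrosynthetic overview

1. Kanzonol L ⇒ one‑carbon annulation of a mirror‑symmetric 3,5‑diprenyl‑2,4,6‑trihydroxy‑deoxybenzoin; the two ortho OH groups are equivalent, so ring closure has no regiochemical issue (pyranone C ring formed last).
2. Key step: both prenyl groups are installed at once by twofold C‑alkylation of the unprotected acylphloroglucinol through dearomatised cyclohexadienone tautomers, with the B‑ring tosylate removed in the same pot.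
3. Deoxybenzoin ⇒ phloroglucinol + chromenyl acetonitrile (Hoesch acylation; the A ring is bought as phloroglucinol and its three‑fold symmetry is broken here).
4. Nitrile ⇒ aldehyde (TosMIC) ⇒ aryl 1,1‑dimethylpropargyl ether (Claisen/oxa‑6π; B‑ring pyran formed first) ⇒ 2,4‑dihydroxybenzaldehyde.
5. One tosyl group does three jobs: it directs the propargylation to O‑2, tames the chromene towards acid, and blocks the B‑ring oxygen during prenylation.

## Route

**Step 1**
Reactants: 1, 2,4‑dihydroxybenzaldehyde; 2, p‑toluenesulfonyl chloride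
Product: 3, 4‑formyl‑3‑hydroxyphenyl 4‑methylbenzenesulfonate
Conditions: TsCl (1.05 equiv), K2CO3, acetone, 0 °C → rt
Reagents that add atoms: TsCl, Cc1ccc(cc1)S(Cl)(=O)=O
Why: Chemoselective O‑sulfonylation: the 2‑OH is tied up in a hydrogen bond to the formyl group and the 4‑OH (para to CHO) is the more acidic, so only O‑4 reacts.

**Step 2**
Reactants: 3; 4, 3‑chloro‑3‑methylbut‑1‑yne
Product: 5, 4‑formyl‑3‑[(2‑methylbut‑3‑yn‑2‑yl)oxy]phenyl 4‑methylbenzenesulfonate
Conditions: 4 (1.5 equiv), DBU, CuCl2·2H2O (1 mol %), MeCN, 0 °C → rt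
Reagents that add atoms: 3‑chloro‑3‑methylbut‑1‑yne, CC(C)(Cl)C#C
Why: Copper‑catalysed propargylic etherification (Godfrey‑type) of the only free phenol, which forms the tertiary aryl propargyl ether without E2 elimination; the tosylate is inert to DBU at this temperature.

**Step 3**
Reactants: 5
Product: 6, 8‑formyl‑2,2‑dimethyl‑2H‑chromen‑5‑yl 4‑methylbenzenesulfonate
Conditions: 1,2‑dichlorobenzene, 170 °C, 3 h
Reagents that add atoms: none
Why: Aromatic propargyl Claisen rearrangement (transient allenyl cyclohexadienone), then enolisation, 1,5‑H shift and oxa‑6π electrocyclisation; C‑3 is the only free ortho position, so the pyran must close on the oxygen ortho to the formyl group.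

**Step 4**
Reactants: 6; 7, tosylmethyl isocyanide (TosMIC)
Product: 8, 8‑(cyanomethyl)‑2,2‑dimethyl‑2H‑chromen‑5‑yl 4‑methylbenzenesulfonate
Conditions: TosMIC (1.3 equiv), t‑BuOK (2.4 equiv), DME, −40 °C; then MeOH, 65 °C, 20 min
Reagents that add atoms: TosMIC, [C-]#[N+]CS(=O)(=O)c1ccc(C)cc1 (supplies the nitrile C and N)
Why: Van Leusen reductive cyanation converts ArCHO into ArCH2CN in one operation; the aryl tosylate is cleaved only slowly by methoxide and should largely survive the short reflux.

**Step 5**
Reactants: 8; 9, phloroglucinol (anhydrous, 1.2 equiv); 10, water (hydrolysis)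
Product: 11, 2,2‑dimethyl‑8‑[2‑oxo‑2‑(2,4,6‑trihydroxyphenyl)ethyl]‑2H‑chromen‑5‑yl 4‑methylbenzenesulfonate
Conditions: ZnCl2, HCl(g), Et2O, 0 °C → 4 °C, 16 h; then H2O, 90 °C, 1 h
Reagents that add atoms: water, O (ketone oxygen)
Why: Houben–Hoesch C‑acylation of phloroglucinol gives the ketiminium salt, hydrolysed to the ketone and stopping at mono‑acylation; the electron‑withdrawing sulfonate removes the second oxygen donor that would stabilise a C‑4 chromene cation, which is what lets the chromene tolerate HCl.

**Step 6 (key step)**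
Reactants: 11; 12, prenyl bromide (1‑bromo‑3‑methylbut‑2‑ene)
Product: 13, 2‑(5‑hydroxy‑2,2‑dimethyl‑2H‑chromen‑8‑yl)‑1‑[2,4,6‑trihydroxy‑3,5‑bis(3‑methylbut‑2‑en‑1‑yl)phenyl]ethan‑1‑one
Conditions: prenyl bromide (2.3 equiv), 10 % aq KOH, 0 °C, Ar, 2 h, then rt 30 min; then KOH, MeOH, Na2S2O4 (cat.), 65 °C, Ar; AcOH/ice to pH 5
Reagents that add atoms: prenyl bromide, CC(C)=CCBr (two equivalents incorporated)
Why: Twofold C‑alkylation of the ambident acylphloroglucinol phenoxide (the deoxyhumulone‑type reaction, C‑selective in water) gives cyclohexadienones that re‑aromatise by tautomerisation at the two equivalent ring CH positions, while the tosylate blocks the B‑ring oxygen and is saponified only after the excess prenyl bromide has been solvolysed.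

**Step 7**
Reactants: 13; 14, tert‑butoxybis(dimethylamino)methane (Bredereck's reagent)
Product: 15, Kanzonol L, 5,7‑dihydroxy‑3‑(5‑hydroxy‑2,2‑dimethyl‑2H‑chromen‑8‑yl)‑6,8‑bis(3‑methylbut‑2‑en‑1‑yl)‑4H‑chromen‑4‑one
Conditions: t‑BuOCH(NMe2)2 (4 equiv), THF, 60 °C; then aq AcOH (pH 4–5), rt
Reagents that add atoms: Bredereck's reagent, CN(C)C(OC(C)(C)C)N(C)C (supplies C‑2 as one CH)
Why: Aminomethylenation of the benzylic ketone CH2 followed by addition–elimination cyclisation of an ortho OH (enaminone route to isoflavones) under acid‑free conditions that spare the prenyl and chromene groups; the reagent cannot O‑methylate, and either equivalent ortho OH gives the same product.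

## Compound list

1 | 2,4‑dihydroxybenzaldehyde | O=Cc1ccc(O)cc1O | starting material
2 | p‑toluenesulfonyl chloride | Cc1ccc(cc1)S(Cl)(=O)=O | starting material
3 | 4‑formyl‑3‑hydroxyphenyl 4‑methylbenzenesulfonate | Cc1ccc(cc1)S(=O)(=O)Oc1ccc(C=O)c(O)c1 | intermediate
4 | 3‑chloro‑3‑methylbut‑1‑yne | CC(C)(Cl)C#C | starting material
5 | 4‑formyl‑3‑[(2‑methylbut‑3‑yn‑2‑yl)oxy]phenyl 4‑methylbenzenesulfonate | Cc1ccc(cc1)S(=O)(=O)Oc1ccc(C=O)c(OC(C)(C)C#C)c1 | intermediate
6 | 8‑formyl‑2,2‑dimethyl‑2H‑chromen‑5‑yl 4‑methylbenzenesulfonate | Cc1ccc(cc1)S(=O)(=O)Oc1ccc(C=O)c2OC(C)(C)C=Cc12 | intermediate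
7 | tosylmethyl isocyanide | [C-]#[N+]CS(=O)(=O)c1ccc(C)cc1 | starting material
8 | 8‑(cyanomethyl)‑2,2‑dimethyl‑2H‑chromen‑5‑yl 4‑methylbenzenesulfonate | Cc1ccc(cc1)S(=O)(=O)Oc1ccc(CC#N)c2OC(C)(C)C=Cc12 | intermediate
9 | phloroglucinol | Oc1cc(O)cc(O)c1 | starting material
10 | water | O | starting material (reagent)
11 | 2,2‑dimethyl‑8‑[2‑oxo‑2‑(2,4,6‑trihydroxyphenyl)ethyl]‑2H‑chromen‑5‑yl 4‑methylbenzenesulfonate | Cc1ccc(cc1)S(=O)(=O)Oc1ccc(CC(=O)c3c(O)cc(O)cc3O)c2OC(C)(C)C=Cc12 | intermediate
12 | prenyl bromide | CC(C)=CCBr | starting material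
13 | 2‑(5‑hydroxy‑2,2‑dimethyl‑2H‑chromen‑8‑yl)‑1‑[2,4,6‑trihydroxy‑3,5‑bis(3‑methylbut‑2‑en‑1‑yl)phenyl]ethan‑1‑one | CC(C)=CCc1c(O)c(CC=C(C)C)c(O)c(C(=O)Cc2ccc(O)c3C=CC(C)(C)Oc23)c1O | intermediate
14 | tert‑butoxybis(dimethylamino)methane | CN(C)C(OC(C)(C)C)N(C)C | starting material
15 | Kanzonol L | CC(C)=CCc1c(O)c(CC=C(C)C)c2occ(-c3ccc(O)c4c3OC(C)(C)C=C4)c(=O)c2c1O | target

## Summary

Total steps: 7. Longest linear sequence: 7 (phloroglucinol enters at step 5).

Steps most likely to fail, each with a fallback that changes the approach: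

1. **Step 6 (double C‑prenylation and detosylation).** Mono‑ and tri‑alkylated, O‑alkylated and air‑oxidised (humulone‑type) by‑products are expected, so the yield will be moderate at best. Fallback: prenylate the simple ketone 2,4,6‑trihydroxyacetophenone instead, convert it into a MOM‑protected 6,8‑diprenyl‑3‑iodochromone, and join it to a B‑ring boronate (from 6 by Dakin oxidation, triflation and Miyaura borylation) by Suzuki coupling.
2. **Step 5 (Hoesch in the presence of the chromene).** HCl could add to the chromene, or phloroglucinol could hydroarylate it. Fallback: an anionic union in place of Friedel–Crafts chemistry: hydrolyse 8 to the acid, make the Weinreb amide, add 2‑lithio‑1,3,5‑tris(methoxymethoxy)benzene, then remove the MOM groups with mild acid and rejoin at step 6.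
3. **Step 7 (annulation of the unprotected tetraphenol).** Cyclisation may be incomplete or side reactions may occur at the free phenols. Fallback: the Baker–Ollis sequence, in which C‑2 is introduced as an oxalyl unit (ethoxalyl chloride/pyridine to the 2‑ethoxycarbonyl isoflavone) and then removed by saponification and decarboxylation.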